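The trans-2,5-disubstituted oxolane (ring O, C5–C8; ester carbonyl = C1) is disconnected at O–C5 and C5–C4, with a temporary ketone at C6. In the key step a copper carbenoid made from an allyloxy diazoketone is captured by the ether oxygen, and the resulting oxonium ylide relays its allyl group to C5 by a [2,3]-shift. One operation thus closes the ring, sets C5 trans to the C8 alkynyl group and installs C4 and C3; it exploits ring carbon C5, bonded to the ring oxygen and to the C4–C2 trimethylene arm, as landing site for an O-allyl group. The precursor is an (S)-propargylic allyl ether with a CH2–CO–CHN2 arm and a silyl-capped alkyne. The C11–C20 bromodienyl iodide is attached last.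

Key step: step 7

Remark: carbons are numbered C1 (ester carbonyl) to C20 (CHBr) as in the target; diazomethane is taken as an ethereal solution prepared beforehand from N-methyl-N-nitroso-p-toluenesulfonamide, and the transfer hydrogenation of step 3 is assumed to follow the facial sense established for simple silyl ynones.

Step 1
Reactants: 1 3-(triisopropylsilyl)prop-2-ynal; 2 methyl acetate
Product: 4 methyl (±)-3-hydroxy-5-(triisopropylsilyl)pent-4-ynoate, via lithium enolate 3 (not isolated)
Conditions: LiN(i-Pr)2, THF, −78 °C; 2, then 1; AcOH quench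
Reagents that add atoms: methyl acetate 2, COC(C)=O
Why: Aldol addition of a preformed lithium ester enolate to the non-enolisable ynal is fast and 1,2-selective at −78 °C, the bulky silyl cap shielding the alkyne terminus; the carbinol centre is racemic here and is erased in step 2.

Step 2
Reactants: 4 methyl (±)-3-hydroxy-5-(triisopropylsilyl)pent-4-ynoate
Product: 5 methyl 3-oxo-5-(triisopropylsilyl)pent-4-ynoate
Conditions: Dess–Martin periodinane, CH2Cl2, 0 °C → rt
Reagents that add atoms: none
Why: Dess–Martin oxidation of a secondary propargylic alcohol gives the ynone under neutral conditions that leave the ester and the silylalkyne untouched.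

Step 3
Reactants: 5 methyl 3-oxo-5-(triisopropylsilyl)pent-4-ynoate
Product: 6 methyl (3S)-3-hydroxy-5-(triisopropylsilyl)pent-4-ynoate
Conditions: RuCl(p-cymene)[(S,S)-TsDPEN] (1 mol%), HCO2H–Et3N (5:2), CH2Cl2, rt
Reagents that add atoms: none
Why: Noyori asymmetric transfer hydrogenation of an alkynyl ketone, in which the (S,S)-ligand should place the alkyne next to the arene ligand and deliver hydride to give the (S)-propargylic alcohol (future C8), reduces only the C=O bond; the configuration would be checked by Mosher ester analysis.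

Step 4
Reactants: 6 methyl (3S)-3-hydroxy-5-(triisopropylsilyl)pent-4-ynoate; 7 allyl 2,2,2-trichloroacetimidate
Product: 8 methyl (3S)-3-(allyloxy)-5-(triisopropylsilyl)pent-4-ynoate
Conditions: 7 (2 equiv), TfOH (10 mol%), CH2Cl2–cyclohexane, 0 °C → rt
Reagents that add atoms: allyl 2,2,2-trichloroacetimidate 7, C=CCOC(=N)C(Cl)(Cl)Cl
Why: Acid-catalysed O-alkylation with a trichloroacetimidate etherifies the β-hydroxy ester without base, so retro-aldol cleavage and β-elimination are avoided and the C–O bond at C8 is not broken (configuration retained).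

Step 5
Reactants: 8 methyl (3S)-3-(allyloxy)-5-(triisopropylsilyl)pent-4-ynoate
Product: 9 (3S)-3-(allyloxy)-5-(triisopropylsilyl)pent-4-ynoic acid
Conditions: LiOH·H2O, THF–H2O (3:1), 0 °C → rt; 1 M HCl to pH 3
Reagents that add atoms: lithium hydroxide, [Li+].[OH-]
Why: Saponification of a methyl ester with LiOH at 0 °C is mild enough for the triisopropylsilyl alkyne and for the β-alkoxy ester, which would eliminate only under stronger base.

Step 6
Reactants: 9 (3S)-3-(allyloxy)-5-(triisopropylsilyl)pent-4-ynoic acid; 10 diazomethane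
Product: 12 (4S)-4-(allyloxy)-1-diazo-6-(triisopropylsilyl)hex-5-yn-2-one, via mixed anhydride 11 (not isolated)
Conditions: i-BuOCOCl, Et3N, Et2O, −20 °C; then CH2N2, Et2O, 0 °C
Reagents that add atoms: diazomethane 10, C=[N+]=[N-]
Why: Acylation of diazomethane by a mixed carbonic anhydride (the diazoketone stage of an Arndt–Eistert sequence) converts the acid into the α-diazoketone without touching the allyl ether, the alkyne or the stereocentre.

Step 7
Reactants: 12 (4S)-4-(allyloxy)-1-diazo-6-(triisopropylsilyl)hex-5-yn-2-one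
Product: 15 (2R,5S)-2-allyl-5-[(triisopropylsilyl)ethynyl]oxolan-3-one, via copper carbenoid 13 (not isolated), via oxonium ylide 14 (not isolated)
Conditions: Cu(acac)2 (10 mol%), THF, reflux, slow addition of 12
Reagents that add atoms: none
Why: Cu(acac)2 (divalent copper) decomposes the diazoketone with loss of N2 to an electrophilic carbenoid at C5, which a lone pair of the allyl ether oxygen captures to give a five-membered cyclic oxonium ylide (O–C5 bond); a concerted suprafacial [2,3]-sigmatropic shift through a five-membered envelope transition state then moves the allyl group from oxygen to C5 with allylic transposition (C5–C4 bond) and leaves the neutral oxolan-3-one. The closest known reaction type is the copper-catalysed tandem oxonium ylide formation and [2,3]-rearrangement of 4-allyloxy diazoketones to trans-2,5-dialkyl oxolan-3-ones, applied here with an alkynyl group at C8. The oxolanone ring closes by intramolecular attack of oxygen on the carbenoid carbon, the five-membered ylide being kinetically preferred over the six-membered ring that C–H insertion into the O-allyl methylene would give. The new centre C5 is controlled by C8: in the ylide the allyl group on oxygen sits anti to the C8 silylalkynyl substituent and migrates across that face, which places it trans to the substituent (2R,5S). The step needs chemoselectivity for ylide formation over cyclopropanation, attack on the alkyne and C–H insertion, which the electron-rich acetylacetonate ligands and the bulky triisopropylsilyl cap should secure, and a competing [1,2]-shift would give the same constitution.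

Step 8
Reactants: 15 (2R,5S)-2-allyl-5-[(triisopropylsilyl)ethynyl]oxolan-3-one
Product: 16 N'-[(2R,5S)-2-allyl-5-[(triisopropylsilyl)ethynyl]oxolan-3-ylidene]-4-methylbenzenesulfonohydrazide
Conditions: TsNHNH2, MeOH, rt
Reagents that add atoms: 4-methylbenzenesulfonohydrazide, Cc1ccc(cc1)S(=O)(=O)NN
Why: Condensation of the ketone with tosylhydrazide is run without acid at room temperature so that the α-centre C5 should not epimerise through the ene-hydrazine.

Step 9
Reactants: 16 N'-[(2R,5S)-2-allyl-5-[(triisopropylsilyl)ethynyl]oxolan-3-ylidene]-4-methylbenzenesulfonohydrazide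
Product: 19 (2S,5S)-2-allyl-5-[(triisopropylsilyl)ethynyl]oxolane, via tosylhydrazine 17 (not isolated), via alkyldiazene 18 (not isolated)
Conditions: catecholborane, CHCl3, 0 °C; then NaOAc·3H2O, 60 °C
Reagents that add atoms: none
Why: Caglioti-type tosylhydrazone reduction with catecholborane: hydride adds to C=N, acetate-induced loss of sulfinate gives an alkyldiazene that expels N2 to leave CH2 at C6, under conditions too mild for hydroboration of the alkene or the silylalkyne; C5 and C8 are untouched and the descriptor at C5 changes only through the priority rules.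

Step 10
Reactants: 19 (2S,5S)-2-allyl-5-[(triisopropylsilyl)ethynyl]oxolane; 20 methyl acrylate
Product: 21 methyl (2E)-4-[(2S,5S)-5-[(triisopropylsilyl)ethynyl]oxolan-2-yl]but-2-enoate
Conditions: 20 (5 equiv), second-generation Grubbs catalyst (5 mol%), CH2Cl2, 40 °C
Reagents that add atoms: methyl acrylate 20, C=CC(=O)OC
Why: Olefin cross-metathesis of a terminal alkene with excess electron-poor acrylate is selective for the (E)-enoate cross product because the acrylate homodimerises slowly, and the hindered silylalkyne should stay out of enyne metathesis.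

Step 11
Reactants: 21 methyl (2E)-4-[(2S,5S)-5-[(triisopropylsilyl)ethynyl]oxolan-2-yl]but-2-enoate
Product: 23 methyl 4-[(2R,5S)-5-[(triisopropylsilyl)ethynyl]oxolan-2-yl]butanoate, via copper enolate 22 (not isolated)
Conditions: [(Ph3P)CuH]6 (0.3 equiv), H2O (2 equiv), toluene, rt
Reagents that add atoms: none
Why: Copper hydride conjugate reduction delivers hydride to the β-carbon of the enoate and water protonates the copper enolate, while the internal silylalkyne and the propargylic ether are not attacked at room temperature.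

Step 12
Reactants: 23 methyl 4-[(2R,5S)-5-[(triisopropylsilyl)ethynyl]oxolan-2-yl]butanoate
Product: 24 methyl 4-[(2R,5S)-5-ethynyloxolan-2-yl]butanoate
Conditions: TBAF, AcOH, THF, 0 °C → rt
Reagents that add atoms: none
Why: Fluoride-induced protodesilylation of the alkynylsilane, buffered with acetic acid, frees the terminal alkyne without hydrolysing the methyl ester or isomerising the propargylic centre C8.

Step 13
Reactants: 25 hept-6-yn-1-ol
Product: 27 (6E)-7-iodohept-6-en-1-ol, via alkenylzirconocene 26 (not isolated)
Conditions: Cp2Zr(H)Cl (2.3 equiv), THF, rt; then I2, 0 °C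
Reagents that add atoms: iodine, II
Why: Hydrozirconation of the terminal alkyne is a syn addition with zirconium at the terminal carbon and iodinolysis proceeds with retention to the (E)-vinyl iodide, the first equivalent of hydride being consumed by the hydroxyl group.

Step 14
Reactants: 27 (6E)-7-iodohept-6-en-1-ol
Product: 28 (6E)-7-iodohept-6-enal
Conditions: Dess–Martin periodinane, CH2Cl2, rt
Reagents that add atoms: none
Why: Dess–Martin oxidation takes the primary alcohol to the aldehyde without over-oxidation and without affecting the vinyl iodide.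

Step 15
Reactants: 28 (6E)-7-iodohept-6-enal; 29 (triphenylphosphoranylidene)acetaldehyde
Product: 30 (2E,8E)-9-iodonona-2,8-dienal
Conditions: 29 (1.1 equiv), toluene, 80 °C
Reagents that add atoms: (triphenylphosphoranylidene)acetaldehyde 29, O=CC=P(c1ccccc1)(c1ccccc1)c1ccccc1
Why: Wittig reaction with the stabilised formylmethylene ylide gives the (E)-enal, and the conjugated product aldehyde reacts more slowly than the saturated one, which limits a second homologation.

Step 16
Reactants: 30 (2E,8E)-9-iodonona-2,8-dienal; 31 bromoform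
Product: 32 (1E,3E,9E)-1-bromo-10-iododeca-1,3,9-triene
Conditions: CrBr2 (6 equiv), CHBr3 (2 equiv), THF, 0 °C → rt
Reagents that add atoms: bromoform 31, BrC(Br)Br
Why: Takai–Utimoto olefination, in which the geminal dichromium species from bromoform adds to the aldehyde and eliminates to the (E)-vinyl bromide; CrBr2 excludes chloride incorporation and the alkenyl iodide should be inert to divalent chromium without nickel.

Step 17
Reactants: 24 methyl 4-[(2R,5S)-5-ethynyloxolan-2-yl]butanoate; 32 (1E,3E,9E)-1-bromo-10-iododeca-1,3,9-triene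
Product: 33 methyl 4-[(2R,5S)-5-[(3E,9E,11E)-12-bromododeca-3,9,11-trien-1-yn-1-yl]oxolan-2-yl]butanoate
Conditions: Pd(PPh3)4 (5 mol%), CuI (10 mol%), i-Pr2NH, THF (degassed), 0 °C → rt, 32 (1.2 equiv)
Reagents that add atoms: (1E,3E,9E)-1-bromo-10-iododeca-1,3,9-triene 32, Br/C=C/C=C/CCCC/C=C/I
Why: Sonogashira coupling, in which oxidative addition of zerovalent palladium to the alkenyl iodide is much faster than to the dienyl bromide at or below room temperature, so with the alkyne as limiting partner the C10–C11 bond should form with retention of the (E)-geometry and the bromodiene should survive.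

Compound list
1 | 3-(triisopropylsilyl)prop-2-ynal | O=CC#C[Si](C(C)C)(C(C)C)C(C)C | starting material
2 | methyl acetate | COC(C)=O | starting material
3 | lithium 1-methoxyethen-1-olate | C=C(OC)O[Li] | intermediate (not isolated)
4 | methyl (±)-3-hydroxy-5-(triisopropylsilyl)pent-4-ynoate | COC(=O)CC(O)C#C[Si](C(C)C)(C(C)C)C(C)C | intermediate
5 | methyl 3-oxo-5-(triisopropylsilyl)pent-4-ynoate | COC(=O)CC(=O)C#C[Si](C(C)C)(C(C)C)C(C)C | intermediate
6 | methyl (3S)-3-hydroxy-5-(triisopropylsilyl)pent-4-ynoate | COC(=O)C[C@H](O)C#C[Si](C(C)C)(C(C)C)C(C)C | intermediate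
7 | allyl 2,2,2-trichloroacetimidate | C=CCOC(=N)C(Cl)(Cl)Cl | starting material
8 | methyl (3S)-3-(allyloxy)-5-(triisopropylsilyl)pent-4-ynoate | COC(=O)C[C@H](OCC=C)C#C[Si](C(C)C)(C(C)C)C(C)C | intermediate
9 | (3S)-3-(allyloxy)-5-(triisopropylsilyl)pent-4-ynoic acid | OC(=O)C[C@H](OCC=C)C#C[Si](C(C)C)(C(C)C)C(C)C | intermediate
10 | diazomethane | C=[N+]=[N-] | starting material
11 | (3S)-3-(allyloxy)-5-(triisopropylsilyl)pent-4-ynoic isobutyl carbonic anhydride | CC(C)COC(=O)OC(=O)C[C@H](OCC=C)C#C[Si](C(C)C)(C(C)C)C(C)C | intermediate (not isolated)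
12 | (4S)-4-(allyloxy)-1-diazo-6-(triisopropylsilyl)hex-5-yn-2-one | [N-]=[N+]=CC(=O)C[C@@H](C#C[Si](C(C)C)(C(C)C)C(C)C)OCC=C | intermediate
13 | copper carbenoid of 12 (acac ligands on copper not drawn) | C=CCO[C@@H](CC(=O)C=[Cu])C#C[Si](C(C)C)(C(C)C)C(C)C | intermediate (not isolated)
14 | (5S)-1-allyl-3-oxo-5-[(triisopropylsilyl)ethynyl]oxolan-1-ium-2-ide | C=CC[O+]1[CH-]C(=O)C[C@H]1C#C[Si](C(C)C)(C(C)C)C(C)C | intermediate (not isolated)
15 | (2R,5S)-2-allyl-5-[(triisopropylsilyl)ethynyl]oxolan-3-one | C=CC[C@@H]1C(=O)C[C@@H](C#C[Si](C(C)C)(C(C)C)C(C)C)O1 | intermediate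
16 | N'-[(2R,5S)-2-allyl-5-[(triisopropylsilyl)ethynyl]oxolan-3-ylidene]-4-methylbenzenesulfonohydrazide | C=CC[C@@H]1C(=NNS(=O)(=O)c2ccc(C)cc2)C[C@@H](C#C[Si](C(C)C)(C(C)C)C(C)C)O1 | intermediate
17 | N'-[(2R,5S)-2-allyl-5-[(triisopropylsilyl)ethynyl]oxolan-3-yl]-4-methylbenzenesulfonohydrazide (C3 epimers, formed as its N-catecholboryl derivative) | C=CC[C@@H]1C(NNS(=O)(=O)c2ccc(C)cc2)C[C@@H](C#C[Si](C(C)C)(C(C)C)C(C)C)O1 | intermediate (not isolated)
18 | [(2R,5S)-2-allyl-5-[(triisopropylsilyl)ethynyl]oxolan-3-yl]diazene | C=CC[C@@H]1C(N=N)C[C@@H](C#C[Si](C(C)C)(C(C)C)C(C)C)O1 | intermediate (not isolated)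
19 | (2S,5S)-2-allyl-5-[(triisopropylsilyl)ethynyl]oxolane | C=CC[C@@H]1CC[C@@H](C#C[Si](C(C)C)(C(C)C)C(C)C)O1 | intermediate
20 | methyl acrylate | C=CC(=O)OC | starting material
21 | methyl (2E)-4-[(2S,5S)-5-[(triisopropylsilyl)ethynyl]oxolan-2-yl]but-2-enoate | COC(=O)/C=C/C[C@@H]1CC[C@@H](C#C[Si](C(C)C)(C(C)C)C(C)C)O1 | intermediate
22 | copper enolate of 23 (ketene acetal form, Ph3P on copper not drawn) | COC(O[Cu])=CCC[C@@H]1CC[C@@H](C#C[Si](C(C)C)(C(C)C)C(C)C)O1 | intermediate (not isolated)
23 | methyl 4-[(2R,5S)-5-[(triisopropylsilyl)ethynyl]oxolan-2-yl]butanoate | COC(=O)CCC[C@@H]1CC[C@@H](C#C[Si](C(C)C)(C(C)C)C(C)C)O1 | intermediate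
24 | methyl 4-[(2R,5S)-5-ethynyloxolan-2-yl]butanoate | COC(=O)CCC[C@@H]1CC[C@@H](C#C)O1 | intermediate
25 | hept-6-yn-1-ol | C#CCCCCCO | starting material
26 | (E)-alkenylzirconocene chloride of 25, O-zirconated (Cp drawn σ-bonded) | Cl[Zr](/C=C/CCCCCO[Zr](Cl)(C1C=CC=C1)C1C=CC=C1)(C1C=CC=C1)C1C=CC=C1 | intermediate (not isolated)
27 | (6E)-7-iodohept-6-en-1-ol | OCCCCC/C=C/I | intermediate
28 | (6E)-7-iodohept-6-enal | O=CCCCC/C=C/I | intermediate
29 | (triphenylphosphoranylidene)acetaldehyde | O=CC=P(c1ccccc1)(c1ccccc1)c1ccccc1 | starting material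
30 | (2E,8E)-9-iodonona-2,8-dienal | O=C/C=C/CCCC/C=C/I | intermediate
31 | bromoform | BrC(Br)Br | starting material
32 | (1E,3E,9E)-1-bromo-10-iododeca-1,3,9-triene | Br/C=C/C=C/CCCC/C=C/I | intermediate
33 | methyl 4-[(2R,5S)-5-[(3E,9E,11E)-12-bromododeca-3,9,11-trien-1-yn-1-yl]oxolan-2-yl]butanoate | COC(=O)CCC[C@@H]1CC[C@@H](C#C/C=C/CCCC/C=C/C=C/Br)O1 | target

Total step count: 17. Longest linear sequence: 13 steps (steps 1–12 and 17); steps 13–16 build the C11–C20 fragment.

Steps most likely to fail

Step 7. The carbenoid may be diverted into C–H insertion, reaction with the alkyne or dimerisation, or the allyl transfer may show insufficient trans selectivity because a slim alkynyl group biases the ylide only weakly. The fallback closes the ring by oxidative cyclisation instead. It sets out from aldehyde 1: addition of but-3-enylmagnesium bromide gives (±)-1-(triisopropylsilyl)hept-6-en-1-yn-3-ol F1, Dess–Martin oxidation gives 1-(triisopropylsilyl)hept-6-en-1-yn-3-one F2, and transfer hydrogenation with RuCl(p-cymene)[(S,S)-TsDPEN] in i-PrOH gives (3S)-1-(triisopropylsilyl)hept-6-en-1-yn-3-ol F3. Mukaiyama aerobic oxidative cyclisation (Co(modp)2, divalent cobalt, modp = 1-morpholinocarbamoyl-4,4-dimethylpentane-1,3-dionate; O2, t-BuOOH, i-PrOH, 55 °C), known to turn pent-4-en-1-ols into trans-2,5-disubstituted oxolanes, should give [(2S,5S)-5-[(triisopropylsilyl)ethynyl]oxolan-2-yl]methanol F4. Appel iodination (I2, PPh3, imidazole) gives (2S,5S)-2-(iodomethyl)-5-[(triisopropylsilyl)ethynyl]oxolane F5, and Giese addition of its primary radical to methyl acrylate 20 (Bu3SnH, AIBN, benzene, 80 °C) comes back to the route at ester 23.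

Step 9. The diazene stage may be diverted into eliminative opening of the ring (loss of the C5–O bond, Kishner–Leonard type), or C5 may epimerise at the hydrazone stage. The fallback removes the ketone by radical deoxygenation. It sets out from ketone 15: NaBH4 in MeOH at −20 °C gives (2R,5S)-2-allyl-5-[(triisopropylsilyl)ethynyl]oxolan-3-ol F6 (either C3 epimer serves), 1,1'-thiocarbonyldiimidazole in toluene at 70 °C gives O-[(2R,5S)-2-allyl-5-[(triisopropylsilyl)ethynyl]oxolan-3-yl] 1H-imidazole-1-carbothioate F7, and Barton–McCombie reduction (Bu3SnH, AIBN, toluene, 90 °C) comes back to the route at oxolane 19.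

Step 16. The bromo-olefination may give incomplete E/Z control at C19=C20 or halide exchange at chromium, and the isomers would be hard to separate. The fallback makes the bromodiene stereospecifically from an alkyne. It sets out from enal 30: Colvin homologation with lithiated trimethylsilyldiazomethane (TMSCHN2, LiN(i-Pr)2, THF, −78 °C → rt) gives (1E,7E)-1-iododeca-1,7-dien-9-yne F8, and hydrozirconation with Cp2Zr(H)Cl followed by N-bromosuccinimide (syn addition, bromination with retention) comes back to the route at triene 32.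

Further compounds
F1 | step 7 | (±)-1-(triisopropylsilyl)hept-6-en-1-yn-3-ol | C=CCCC(O)C#C[Si](C(C)C)(C(C)C)C(C)C
F2 | step 7 | 1-(triisopropylsilyl)hept-6-en-1-yn-3-one | C=CCCC(=O)C#C[Si](C(C)C)(C(C)C)C(C)C
F3 | step 7 | (3S)-1-(triisopropylsilyl)hept-6-en-1-yn-3-ol | C=CCC[C@H](O)C#C[Si](C(C)C)(C(C)C)C(C)C
F4 | step 7 | [(2S,5S)-5-[(triisopropylsilyl)ethynyl]oxolan-2-yl]methanol | OC[C@@H]1CC[C@@H](C#C[Si](C(C)C)(C(C)C)C(C)C)O1
F5 | step 7 | (2S,5S)-2-(iodomethyl)-5-[(triisopropylsilyl)ethynyl]oxolane | IC[C@@H]1CC[C@@H](C#C[Si](C(C)C)(C(C)C)C(C)C)O1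
F6 | step 9 | (2R,5S)-2-allyl-5-[(triisopropylsilyl)ethynyl]oxolan-3-ol (C3 epimers) | C=CC[C@@H]1C(O)C[C@@H](C#C[Si](C(C)C)(C(C)C)C(C)C)O1
F7 | step 9 | O-[(2R,5S)-2-allyl-5-[(triisopropylsilyl)ethynyl]oxolan-3-yl] 1H-imidazole-1-carbothioate | C=CC[C@@H]1C(OC(=S)n2ccnc2)C[C@@H](C#C[Si](C(C)C)(C(C)C)C(C)C)O1
F8 | step 16 | (1E,7E)-1-iododeca-1,7-dien-9-yne | I/C=C/CCCC/C=C/C#C
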